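At 8.00 min the noon flask still holds 53.2% of its Q and the midnight flask 37.6%, and the whole reckoning starts from that gap. The proposed steps take Q to E by itself, to J and back, and in pairs to Z, which goes on to D or meets Q to give G.

| flask | Q | remark | time |
|---|---|---|---|
| noon | 0.038 M | run made earlier |  |
| midnight | 0.19 M | run made earlier |  |
| north-west | 0.10 M |  | 80 min |
| south-east | 0.20 M |  | 80 min |
| east | 0.060 M |  | 80 min |
| south | 0.12 M |  | 80 min |
| west | 0.30 M |  | 80 min |

| run | time / min | E / % | Q / % |
|---|---|---|---|
| noon | 8.00 | 16.0 | 53.2 |
| noon | 15.0 | 26.0 | 34.7 |
| noon | 25.0 | 33.9 | 23.1 |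
| noon | 30.0 | 36.9 | 18.7 |
| noon | 40.0 | 42.9 | 15.8 |
| noon | 50.0 | 43.9 | 13.4 |
| noon | 60.0 | 48.9 | 11.7 |
| midnight | 8.00 | 11.6 | 37.6 |
| midnight | 15.0 | 19.2 | 22.7 |
| midnight | 25.0 | 22.7 | 13.7 |
| midnight | 30.0 | 25.7 | 12.8 |
| midnight | 40.0 | 31.5 | 10.2 |
| midnight | 50.0 | 30.8 | 7.5 |
| midnight | 60.0 | 33.3 | 6.9 |

(readings scatter by 1 percentage point)

- percentages count the Q that a species holds: one Z or D counts as two
- percentages count the Q that a species holds: one G counts as three
- what was read earlier has a scatter of 1 percentage point, one standard deviation
- steps that have been proposed: Z -> D; Q <-> J; 2 Q -> Z; Q -> E; Q + Z -> G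

- ranking by amount of E, in percent of the Q charged, from high to low, at 80 min (north-west / south-east / east / south / west)
- the amount of E, in percent of the Q charged of the flask you put first, at 80 min
- the amount of E, in percent of the Q charged of the flask you put last, at 80 min

Read the first row of each table, column against column. Taken as a steady fractional fall, noon's Q drops at 0.0789 /min and midnight's at 0.122 /min. The mean amounts of Q over that stretch are 0.0282 M and 0.121 M. The steps of one Q by itself, to E and to J, remove the same fraction per minute in both flasks, so I give the difference to pairing, which makes its coefficient in Q used 0.466 /M/min; two Q go at each turn, so this coefficient counts Q used and is not the constant of the step.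

Now the E column: noon's 16.0%, set against its mean Q, gives 0.0270 /min for the step to E.

Divide the two and you have the crossing concentration, the amount of Q at which the step to E and pairing use Q equally fast: 0.0578 M, a reading that carries the scatter. Above it pairing uses Q faster; below it the step to E does. The crossing over the charge is a starting selectivity factor, E's rate over pairing's.

East, with the smallest charge, starts at 0.964. West, with the largest, starts at 0.193. I therefore rank the flasks by rising charge, though this ratio gives no percentages.

The forecast ranks them east > north-west > south > south-east > west, with 48% and 32.5%, on the ground that “E is the first-order channel, so its share falls as the charge rises”.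

The flasks give east > north-west > south > south-east > west, with 51.0% and 30.9%.

    Z → D (k = 0.120 /min)
    Q ⇌ J (K = 1.40, k = 0.0390 /min)
    2 Q → Z (k = 0.250 /M/min)
    Q → E (k = 0.0280 /min)
    Q + Z → G (k = 0.0320 /M/min)

West's reckoned ratio of 0.193 stands beside the 0.19 of the flask at the start. Take a neighbour like west but charged with 0.075 M: its ratio is 0.771, so it starts just above the crossing. At 80.0 min it holds E at 48.8%, above D at 24.6%, whereas west holds E at 30.9%, below D at 51.8%.

The readings are calculated for an exercise; noise was put on by code.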